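## Retrosynthetic overview

1. Ring numbering: C1 = CH–OAc, C3(Me)=C4, C7(Me)(OH), C8=C9, C10(i-Pr), C13 = quaternary C–CHO; the target is (1S,3E,7R,8E,10S,13S). The acetate and aldehyde come last from macrocyclic triol 39 (selective primary-alcohol oxidation, then acetylation of the secondary OH).
2. The only ring (13-membered carbocycle) is closed in step 29 by an intramolecular B-alkyl Suzuki coupling forming C4–C5 (C4 vinyl iodide plus the 9-BBN adduct of the C5=C6 vinyl group).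
3. C8=C9 (E) comes from a Julia–Kocienski union of aldehyde 10 (C5–C8) with PT-sulfone 34 (C9–C13 and C1–C4).
4. In 34, C1 is set by ketoreductase reduction of β-keto ester 11, C13 by two Fráter–Seebach alkylations (MeI, then allyl bromide), and C10 by CBS reduction followed by anti-SN2' cuprate chirality transfer. The C3=C4–I unit comes from zirconium-catalysed carboalumination.
5. In 10, C7 is set by Sharpless epoxidation of an achiral allylic alcohol (the first stereocentre of the route), followed by reductive opening of the epoxy iodide.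

Assumption: ethyl 5-(benzyloxy)-3-oxopentanoate (11) is taken as a catalogue compound.

Abbreviations: TBS = tert-butyldimethylsilyl, TES = triethylsilyl, Piv = 2,2-dimethylpropanoyl, PT = 1-phenyl-1H-tetrazol-5-yl, Bn = benzyl, 9-BBN = 9-borabicyclo[3.3.1]nonane, DMP = Dess–Martin periodinane.

## Route

**Aldehyde fragment 10 (C5–C8)**

Step 1
Reactants: 1 3-methylbut-2-en-1-yl acetate (prenyl acetate)
Product: 2 (2E)-4-hydroxy-3-methylbut-2-en-1-yl acetate
Conditions: SeO2 (0.3 equiv), t-BuOOH (2 equiv), salicylic acid (cat.), CH2Cl2, rt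
Reagents that add atoms: tert-butyl hydroperoxide CC(C)(C)OO
Why: SeO2-catalysed allylic oxidation (ene reaction then [2,3]-shift) hydroxylates the (E)-methyl group of the trisubstituted alkene selectively.

Step 2
Reactants: 2 (2E)-4-hydroxy-3-methylbut-2-en-1-yl acetate
Product: 3 (2E)-4-(acetyloxy)-2-methylbut-2-en-1-yl 2,2-dimethylpropanoate
Conditions: PivCl, pyridine, DMAP (cat.), CH2Cl2, 0 °C
Reagents that add atoms: pivaloyl chloride CC(C)(C)C(=O)Cl
Why: Simple O-acylation puts a robust ester on the oxygen that will become the aldehyde carbon's oxygen.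

Step 3
Reactants: 3 (2E)-4-(acetyloxy)-2-methylbut-2-en-1-yl 2,2-dimethylpropanoate
Product: 4 (2E)-4-hydroxy-2-methylbut-2-en-1-yl 2,2-dimethylpropanoate
Conditions: K2CO3 (0.2 equiv), MeOH, 0 °C
Reagents that add atoms: none
Why: Transesterification removes the unhindered primary acetate much faster than the pivalate.

Step 4
Reactants: 4 (2E)-4-hydroxy-2-methylbut-2-en-1-yl 2,2-dimethylpropanoate
Product: 5 [(2S,3S)-3-(hydroxymethyl)-2-methyloxiran-2-yl]methyl 2,2-dimethylpropanoate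
Conditions: Ti(OiPr)4 (10 mol %), L-(+)-diethyl tartrate (12 mol %), t-BuOOH, 4 Å MS, CH2Cl2, −20 °C
Reagents that add atoms: tert-butyl hydroperoxide CC(C)(C)OO
Why: Katsuki–Sharpless asymmetric epoxidation; L-(+)-tartrate delivers oxygen to the same face as in geraniol → (2S,3S)-epoxygeraniol, and the E alkene fixes the trans epoxide, so both centres (the quaternary one is the future C7) are set by the catalyst.

Step 5
Reactants: 5 [(2S,3S)-3-(hydroxymethyl)-2-methyloxiran-2-yl]methyl 2,2-dimethylpropanoate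
Product: 6 [(2S,3R)-3-(iodomethyl)-2-methyloxiran-2-yl]methyl 2,2-dimethylpropanoate
Conditions: I2, PPh3, imidazole, CH2Cl2, 0 °C
Reagents that add atoms: iodine II
Why: Appel-type iodination of the primary alcohol leaves both epoxide centres untouched (the descriptor change is only a CIP priority change).

Step 6
Reactants: 6 [(2S,3R)-3-(iodomethyl)-2-methyloxiran-2-yl]methyl 2,2-dimethylpropanoate
Product: 7 (2R)-2-hydroxy-2-methylbut-3-en-1-yl 2,2-dimethylpropanoate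
Conditions: Zn dust, AcOH, EtOH, 50 °C
Reagents that add atoms: none
Why: Reductive fragmentation (zinc insertion into C–I, then β-elimination opening the epoxide) gives the tertiary vinyl carbinol without touching the tertiary C–O bond, so its configuration is retained.

Step 7
Reactants: 7 (2R)-2-hydroxy-2-methylbut-3-en-1-yl 2,2-dimethylpropanoate
Product: 8 (2R)-2-methyl-2-[(triethylsilyl)oxy]but-3-en-1-yl 2,2-dimethylpropanoate
Conditions: TESOTf, 2,6-lutidine, CH2Cl2, −78 → 0 °C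
Reagents that add atoms: triethylsilyl trifluoromethanesulfonate CC[Si](CC)(CC)OS(=O)(=O)C(F)(F)F
Why: Silyl triflate silylation is the standard way to protect a tertiary alcohol.

Step 8
Reactants: 8 (2R)-2-methyl-2-[(triethylsilyl)oxy]but-3-en-1-yl 2,2-dimethylpropanoate
Product: 9 (2R)-2-methyl-2-[(triethylsilyl)oxy]but-3-en-1-ol
Conditions: i-Bu2AlH (2.2 equiv), CH2Cl2, −78 °C
Reagents that add atoms: none
Why: Reductive ester cleavage with an aluminium hydride frees the primary alcohol under non-basic conditions that leave the tertiary TES ether in place.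

Step 9
Reactants: 9 (2R)-2-methyl-2-[(triethylsilyl)oxy]but-3-en-1-ol
Product: 10 (2R)-2-methyl-2-[(triethylsilyl)oxy]but-3-enal
Conditions: DMP, NaHCO3, CH2Cl2, rt
Reagents that add atoms: none
Why: Dess–Martin oxidation gives an aldehyde with no α-hydrogen, so the stereocentre cannot epimerise.

**Sulfone fragment 34 (C9–C13, C1–C4)**

Step 10
Reactants: 11 ethyl 5-(benzyloxy)-3-oxopentanoate
Product: 12 ethyl (3S)-5-(benzyloxy)-3-hydroxypentanoate
Conditions: (S)-selective ketoreductase, NADP+ (cat.), i-PrOH, phosphate buffer pH 7, 30 °C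
Reagents that add atoms: none
Why: A ketoreductase (NADPH-dependent alcohol dehydrogenase class, cofactor recycled by i-PrOH) delivers hydride to one face of the β-keto ester and sets the (3S) carbinol (future C1).

Step 11
Reactants: 12 ethyl (3S)-5-(benzyloxy)-3-hydroxypentanoate
Product: 14 ethyl (2S,3S)-5-(benzyloxy)-3-hydroxy-2-methylpentanoate, via dilithium alkoxide-enolate 13 (not isolated)
Conditions: LiN(iPr)2 (2.2 equiv), THF, −78 → −20 °C; MeI, DMPU, −78 → 0 °C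
Reagents that add atoms: iodomethane CI
Why: Fráter–Seebach alkylation: the chelated alkoxide-enolate is methylated on the face anti to the C3 side chain, giving the 2,3-anti ester.

Step 12
Reactants: 14 ethyl (2S,3S)-5-(benzyloxy)-3-hydroxy-2-methylpentanoate
Product: 16 ethyl (2S,3S)-5-(benzyloxy)-3-hydroxy-2-methyl-2-(prop-2-en-1-yl)pentanoate, via dilithium alkoxide-enolate 15 (not isolated)
Conditions: LiN(iPr)2 (2.5 equiv), THF, −78 → −15 °C; allyl bromide, DMPU, −78 → −10 °C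
Reagents that add atoms: allyl bromide C=CCBr
Why: Second Fráter–Seebach alkylation: the chelated tetrasubstituted enolate again takes the electrophile anti to the C3 side chain, so allyl ends anti and methyl syn to the hydroxyl, which is the C13/C1 relationship of the target.

Step 13
Reactants: 16 ethyl (2S,3S)-5-(benzyloxy)-3-hydroxy-2-methyl-2-(prop-2-en-1-yl)pentanoate
Product: 17 (2R,3S)-5-(benzyloxy)-2-methyl-2-(prop-2-en-1-yl)pentane-1,3-diol
Conditions: LiAlH4, THF, 0 °C → rt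
Reagents that add atoms: none
Why: Hydride reduction of the hindered ester gives the primary alcohol that will become the formyl group (the descriptor change at the quaternary carbon is only a CIP priority change).

Step 14
Reactants: 17 (2R,3S)-5-(benzyloxy)-2-methyl-2-(prop-2-en-1-yl)pentane-1,3-diol
Product: 18 (2R,3S)-5-(benzyloxy)-1,3-bis[(tert-butyldimethylsilyl)oxy]-2-methyl-2-(prop-2-en-1-yl)pentane
Conditions: TBSOTf (2.5 equiv), 2,6-lutidine, CH2Cl2, −78 → 0 °C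
Reagents that add atoms: tert-butyldimethylsilyl trifluoromethanesulfonate CC(C)(C)[Si](C)(C)OS(=O)(=O)C(F)(F)F
Why: Silyl triflate silylation protects both the primary and the hindered secondary hydroxyl in one operation.

Step 15
Reactants: 18 (2R,3S)-5-(benzyloxy)-1,3-bis[(tert-butyldimethylsilyl)oxy]-2-methyl-2-(prop-2-en-1-yl)pentane
Product: 20 (4R,5S)-7-(benzyloxy)-5-[(tert-butyldimethylsilyl)oxy]-4-{[(tert-butyldimethylsilyl)oxy]methyl}-4-methylheptan-1-ol, via B-alkyl-9-BBN adduct 19 (not isolated)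
Conditions: 9-BBN, THF, 0 °C → rt; then NaOH, H2O2, 0 °C
Reagents that add atoms: hydrogen peroxide OO
Why: Anti-Markovnikov hydroboration–oxidation of the terminal alkene gives the primary alcohol at the future C10.

Step 16
Reactants: 20 (4R,5S)-7-(benzyloxy)-5-[(tert-butyldimethylsilyl)oxy]-4-{[(tert-butyldimethylsilyl)oxy]methyl}-4-methylheptan-1-ol
Product: 21 (4R,5S)-7-(benzyloxy)-5-[(tert-butyldimethylsilyl)oxy]-4-{[(tert-butyldimethylsilyl)oxy]methyl}-4-methylheptanal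
Conditions: DMP, NaHCO3, CH2Cl2, rt
Reagents that add atoms: none
Why: Dess–Martin oxidation of a primary alcohol to the aldehyde is compatible with silyl and benzyl ethers.

Step 17
Reactants: 21 (4R,5S)-7-(benzyloxy)-5-[(tert-butyldimethylsilyl)oxy]-4-{[(tert-butyldimethylsilyl)oxy]methyl}-4-methylheptanal
Product: 22 (3E,7R,8S)-10-(benzyloxy)-8-[(tert-butyldimethylsilyl)oxy]-7-{[(tert-butyldimethylsilyl)oxy]methyl}-7-methyldec-3-en-2-one
Conditions: Ph3P=CHC(O)CH3, CH2Cl2, 40 °C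
Reagents that add atoms: 1-(triphenyl-λ5-phosphanylidene)propan-2-one CC(=O)C=P(c1ccccc1)(c1ccccc1)c1ccccc1
Why: Wittig olefination with a stabilised ylide gives the (E)-enone.

Step 18
Reactants: 22 (3E,7R,8S)-10-(benzyloxy)-8-[(tert-butyldimethylsilyl)oxy]-7-{[(tert-butyldimethylsilyl)oxy]methyl}-7-methyldec-3-en-2-one
Product: 23 (2R,3E,7R,8S)-10-(benzyloxy)-8-[(tert-butyldimethylsilyl)oxy]-7-{[(tert-butyldimethylsilyl)oxy]methyl}-7-methyldec-3-en-2-ol
Conditions: (S)-2-methyl-CBS-oxazaborolidine (20 mol %), catecholborane, toluene, −78 °C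
Reagents that add atoms: none
Why: Corey–Bakshi–Shibata reduction: the (S)-oxazaborolidine treats alkenyl as the large and methyl as the small group and gives the (2R) allylic alcohol by 1,2-reduction.

Step 19
Reactants: 23 (2R,3E,7R,8S)-10-(benzyloxy)-8-[(tert-butyldimethylsilyl)oxy]-7-{[(tert-butyldimethylsilyl)oxy]methyl}-7-methyldec-3-en-2-ol
Product: 24 (2R,3E,7R,8S)-10-(benzyloxy)-8-[(tert-butyldimethylsilyl)oxy]-7-{[(tert-butyldimethylsilyl)oxy]methyl}-7-methyldec-3-en-2-yl pyridine-2-carboxylate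
Conditions: picolinic acid, DCC, DMAP (cat.), CH2Cl2, rt
Reagents that add atoms: pyridine-2-carboxylic acid OC(=O)c1ccccn1
Why: Steglich esterification installs a chelating leaving group with retention at the carbinol.

Step 20
Reactants: 24 (2R,3E,7R,8S)-10-(benzyloxy)-8-[(tert-butyldimethylsilyl)oxy]-7-{[(tert-butyldimethylsilyl)oxy]methyl}-7-methyldec-3-en-2-yl pyridine-2-carboxylate
Product: 25 (2E,4S,7R,8S)-10-(benzyloxy)-8-[(tert-butyldimethylsilyl)oxy]-7-{[(tert-butyldimethylsilyl)oxy]methyl}-7-methyl-4-(propan-2-yl)dec-2-ene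
Conditions: i-PrMgBr (2 equiv), CuBr·SMe2 (1 equiv), THF, −78 → −40 °C
Reagents that add atoms: isopropylmagnesium bromide CC(C)[Mg]Br
Why: Copper-mediated anti-SN2' allylic substitution: isopropyl enters anti to the picolinate from the H-eclipsed conformer, transferring the (2R) carbinol chirality to the (4S) centre (future C10) and leaving an (E)-propenyl group.

Step 21
Reactants: 25 (2E,4S,7R,8S)-10-(benzyloxy)-8-[(tert-butyldimethylsilyl)oxy]-7-{[(tert-butyldimethylsilyl)oxy]methyl}-7-methyl-4-(propan-2-yl)dec-2-ene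
Product: 26 (3S,4R,7S,8E)-3-[(tert-butyldimethylsilyl)oxy]-4-{[(tert-butyldimethylsilyl)oxy]methyl}-4-methyl-7-(propan-2-yl)dec-8-en-1-ol
Conditions: lithium 4,4'-di-tert-butylbiphenylide, THF, −78 °C
Reagents that add atoms: none
Why: Dissolving-metal-type reductive debenzylation cleaves the benzyl ether while the isolated alkene and the TBS ethers survive.

Step 22
Reactants: 26 (3S,4R,7S,8E)-3-[(tert-butyldimethylsilyl)oxy]-4-{[(tert-butyldimethylsilyl)oxy]methyl}-4-methyl-7-(propan-2-yl)dec-8-en-1-ol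
Product: 27 (3S,4R,7S,8E)-3-[(tert-butyldimethylsilyl)oxy]-4-{[(tert-butyldimethylsilyl)oxy]methyl}-4-methyl-7-(propan-2-yl)dec-8-enal
Conditions: DMP, NaHCO3, CH2Cl2, rt
Reagents that add atoms: none
Why: Buffered Dess–Martin oxidation gives the β-silyloxy aldehyde without elimination.

Step 23
Reactants: 27 (3S,4R,7S,8E)-3-[(tert-butyldimethylsilyl)oxy]-4-{[(tert-butyldimethylsilyl)oxy]methyl}-4-methyl-7-(propan-2-yl)dec-8-enal
Product: 28 (4S,5R,8S,9E)-4-[(tert-butyldimethylsilyl)oxy]-5-{[(tert-butyldimethylsilyl)oxy]methyl}-5-methyl-8-(propan-2-yl)undec-9-en-1-yne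
Conditions: dimethyl (1-diazo-2-oxopropyl)phosphonate, K2CO3, MeOH, 0 °C → rt
Reagents that add atoms: dimethyl (1-diazo-2-oxopropyl)phosphonate CC(=O)C(=[N+]=[N-])P(=O)(OC)OC
Why: Ohira–Bestmann (Seyferth–Gilbert) homologation converts the aldehyde into the terminal alkyne under mild carbonate conditions.

Step 24
Reactants: 28 (4S,5R,8S,9E)-4-[(tert-butyldimethylsilyl)oxy]-5-{[(tert-butyldimethylsilyl)oxy]methyl}-5-methyl-8-(propan-2-yl)undec-9-en-1-yne
Product: 30 (2S,5R,6S)-6-[(tert-butyldimethylsilyl)oxy]-5-{[(tert-butyldimethylsilyl)oxy]methyl}-5-methyl-2-(propan-2-yl)non-8-yn-1-ol, via ynal 29 (not isolated)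
Conditions: O3, CH2Cl2/MeOH, −78 °C; then NaBH4, −78 → 0 °C
Reagents that add atoms: ozone [O-][O+]=O
Why: Ozonolysis with reductive work-up cleaves the only alkene (terminal alkynes react far more slowly) and unveils the C9 carbinol, with the aldehyde reduced cold before it can epimerise.

Step 25
Reactants: 30 (2S,5R,6S)-6-[(tert-butyldimethylsilyl)oxy]-5-{[(tert-butyldimethylsilyl)oxy]methyl}-5-methyl-2-(propan-2-yl)non-8-yn-1-ol
Product: 32 (2S,5R,6S,8E)-6-[(tert-butyldimethylsilyl)oxy]-5-{[(tert-butyldimethylsilyl)oxy]methyl}-9-iodo-5,8-dimethyl-2-(propan-2-yl)non-8-en-1-ol, via alkenyl(dimethyl)alane 31 (not isolated)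
Conditions: AlMe3 (4 equiv), Cp2ZrCl2 (0.5 equiv), CH2Cl2, 0 °C → rt; then I2, THF, −30 °C
Reagents that add atoms: trimethylaluminium C[Al](C)C; iodine II
Why: Negishi zirconium-catalysed carboalumination adds Me–Al syn across the terminal alkyne (methyl to the internal carbon) and iodinolysis proceeds with retention, giving the (E)-trisubstituted vinyl iodide.

Step 26
Reactants: 32 (2S,5R,6S,8E)-6-[(tert-butyldimethylsilyl)oxy]-5-{[(tert-butyldimethylsilyl)oxy]methyl}-9-iodo-5,8-dimethyl-2-(propan-2-yl)non-8-en-1-ol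
Product: 33 5-{[(2S,5R,6S,8E)-6-[(tert-butyldimethylsilyl)oxy]-5-{[(tert-butyldimethylsilyl)oxy]methyl}-9-iodo-5,8-dimethyl-2-(propan-2-yl)non-8-en-1-yl]sulfanyl}-1-phenyl-1H-tetrazole
Conditions: 1-phenyl-1H-tetrazole-5-thiol, PPh3, DIAD, THF, 0 °C → rt
Reagents that add atoms: 1-phenyl-1H-tetrazole-5-thiol Sc1nnnn1-c1ccccc1
Why: Mitsunobu thioetherification at the primary carbon does not involve the adjacent stereocentre.

Step 27
Reactants: 33 5-{[(2S,5R,6S,8E)-6-[(tert-butyldimethylsilyl)oxy]-5-{[(tert-butyldimethylsilyl)oxy]methyl}-9-iodo-5,8-dimethyl-2-(propan-2-yl)non-8-en-1-yl]sulfanyl}-1-phenyl-1H-tetrazole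
Product: 34 5-{[(2S,5R,6S,8E)-6-[(tert-butyldimethylsilyl)oxy]-5-{[(tert-butyldimethylsilyl)oxy]methyl}-9-iodo-5,8-dimethyl-2-(propan-2-yl)non-8-en-1-yl]sulfonyl}-1-phenyl-1H-tetrazole
Conditions: (NH4)6Mo7O24·4H2O (10 mol %), H2O2 (30 %), EtOH, 0 °C → rt
Reagents that add atoms: hydrogen peroxide OO
Why: Molybdate-catalysed sulfide-to-sulfone oxidation is chemoselective for sulfur over the electron-poor iodoalkene.

**Union, ring closure and endgame**

Step 28
Reactants: 34 PT-sulfone (C9–C13, C1–C4); 10 (2R)-2-methyl-2-[(triethylsilyl)oxy]but-3-enal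
Product: 36 (3R,4E,6S,9R,10S,12E)-10-[(tert-butyldimethylsilyl)oxy]-9-{[(tert-butyldimethylsilyl)oxy]methyl}-13-iodo-3,9,12-trimethyl-6-(propan-2-yl)-3-[(triethylsilyl)oxy]trideca-1,4,12-triene, via potassium sulfonyl carbanion 35 (not isolated)
Conditions: KN(SiMe3)2 (1.1 equiv), DME, −60 °C; then 10, −60 °C → rt
Reagents that add atoms: none
Why: Julia–Kocienski olefination: addition of the metalated PT-sulfone to the non-enolisable aldehyde, Smiles rearrangement and loss of SO2 give the (E)-C8=C9 alkene, favoured by the bulk on both sides.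

Step 29
Reactants: 36 (3R,4E,6S,9R,10S,12E)-10-[(tert-butyldimethylsilyl)oxy]-9-{[(tert-butyldimethylsilyl)oxy]methyl}-13-iodo-3,9,12-trimethyl-6-(propan-2-yl)-3-[(triethylsilyl)oxy]trideca-1,4,12-triene
Product: 38 (1S,3E,7R,8E,10S,13R)-1-[(tert-butyldimethylsilyl)oxy]-13-{[(tert-butyldimethylsilyl)oxy]methyl}-3,7,13-trimethyl-10-(propan-2-yl)-7-[(triethylsilyl)oxy]cyclotrideca-3,8-diene, via B-alkyl-9-BBN adduct 37 (not isolated)
Conditions: 9-BBN, THF, rt; then slow addition to PdCl2(dppf) (20 mol %), AsPh3, Cs2CO3, DMF/THF/H2O, 50 °C, 2 mM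
Reagents that add atoms: none
Why: B-alkyl Suzuki–Miyaura macrocyclisation: 9-BBN adds only to the terminal vinyl group (boron at C5) and palladium couples this alkylborane with the vinyl iodide with retention of alkene geometry, closing the 13-membered ring.

Step 30
Reactants: 38 (1S,3E,7R,8E,10S,13R)-1-[(tert-butyldimethylsilyl)oxy]-13-{[(tert-butyldimethylsilyl)oxy]methyl}-3,7,13-trimethyl-10-(propan-2-yl)-7-[(triethylsilyl)oxy]cyclotrideca-3,8-diene
Product: 39 (1S,3E,7R,8E,10S,13R)-13-(hydroxymethyl)-3,7,13-trimethyl-10-(propan-2-yl)cyclotrideca-3,8-diene-1,7-diol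
Conditions: Bu4NF (6 equiv), THF, 50 °C
Reagents that add atoms: none
Why: Fluoride desilylation removes all three silyl ethers at a stage where nothing in the molecule is base-sensitive.

Step 31
Reactants: 39 (1S,3E,7R,8E,10S,13R)-13-(hydroxymethyl)-3,7,13-trimethyl-10-(propan-2-yl)cyclotrideca-3,8-diene-1,7-diol
Product: 40 (1S,3E,7R,8E,10S,13S)-13-formyl-3,7,13-trimethyl-10-(propan-2-yl)cyclotrideca-3,8-diene-1,7-diol
Conditions: TEMPO (20 mol %), PhI(OAc)2, CH2Cl2, rt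
Reagents that add atoms: none
Why: Oxoammonium (TEMPO) oxidation takes the primary alcohol much faster than the hindered secondary one and cannot oxidise the tertiary one, and the α-quaternary aldehyde cannot epimerise.

Step 32
Reactants: 40 (1S,3E,7R,8E,10S,13S)-13-formyl-3,7,13-trimethyl-10-(propan-2-yl)cyclotrideca-3,8-diene-1,7-diol
Product: 41 (1S,3E,7R,8E,10S,13S)-13-formyl-7-hydroxy-3,7,13-trimethyl-10-(propan-2-yl)cyclotrideca-3,8-dien-1-yl acetate
Conditions: Ac2O, pyridine, DMAP (cat.), CH2Cl2, 0 °C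
Reagents that add atoms: acetic anhydride CC(=O)OC(C)=O
Why: DMAP-catalysed acetylation esterifies the secondary C1 hydroxyl, while the tertiary allylic C7 hydroxyl is too hindered to react under these mild conditions.

## Compound list

1 | 3-methylbut-2-en-1-yl acetate | CC(=O)OCC=C(C)C | starting material
2 | (2E)-4-hydroxy-3-methylbut-2-en-1-yl acetate | CC(=O)OC/C=C(C)/CO | intermediate
3 | (2E)-4-(acetyloxy)-2-methylbut-2-en-1-yl 2,2-dimethylpropanoate | CC(=O)OC/C=C(C)/COC(=O)C(C)(C)C | intermediate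
4 | (2E)-4-hydroxy-2-methylbut-2-en-1-yl 2,2-dimethylpropanoate | OC/C=C(C)/COC(=O)C(C)(C)C | intermediate
5 | [(2S,3S)-3-(hydroxymethyl)-2-methyloxiran-2-yl]methyl 2,2-dimethylpropanoate | OC[C@@H]1O[C@@]1(C)COC(=O)C(C)(C)C | intermediate
6 | [(2S,3R)-3-(iodomethyl)-2-methyloxiran-2-yl]methyl 2,2-dimethylpropanoate | IC[C@@H]1O[C@@]1(C)COC(=O)C(C)(C)C | intermediate
7 | (2R)-2-hydroxy-2-methylbut-3-en-1-yl 2,2-dimethylpropanoate | C=C[C@@](C)(O)COC(=O)C(C)(C)C | intermediate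
8 | (2R)-2-methyl-2-[(triethylsilyl)oxy]but-3-en-1-yl 2,2-dimethylpropanoate | C=C[C@@](C)(O[Si](CC)(CC)CC)COC(=O)C(C)(C)C | intermediate
9 | (2R)-2-methyl-2-[(triethylsilyl)oxy]but-3-en-1-ol | C=C[C@@](C)(O[Si](CC)(CC)CC)CO | intermediate
10 | (2R)-2-methyl-2-[(triethylsilyl)oxy]but-3-enal | C=C[C@@](C)(O[Si](CC)(CC)CC)C=O | intermediate
11 | ethyl 5-(benzyloxy)-3-oxopentanoate | CCOC(=O)CC(=O)CCOCc1ccccc1 | starting material
12 | ethyl (3S)-5-(benzyloxy)-3-hydroxypentanoate | CCOC(=O)C[C@@H](O)CCOCc1ccccc1 | intermediate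
13 | dilithium alkoxide-enolate of 12 (chelated; enolate oxygen cis to C3) | [Li+].[Li+].CCO/C([O-])=C/[C@@H]([O-])CCOCc1ccccc1 | intermediate
14 | ethyl (2S,3S)-5-(benzyloxy)-3-hydroxy-2-methylpentanoate | CCOC(=O)[C@@H](C)[C@@H](O)CCOCc1ccccc1 | intermediate
15 | dilithium alkoxide-enolate of 14 (chelated; enolate oxygen cis to C3) | [Li+].[Li+].CCO/C([O-])=C(\C)[C@@H]([O-])CCOCc1ccccc1 | intermediate
16 | ethyl (2S,3S)-5-(benzyloxy)-3-hydroxy-2-methyl-2-(prop-2-en-1-yl)pentanoate | CCOC(=O)[C@@](C)(CC=C)[C@@H](O)CCOCc1ccccc1 | intermediate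
17 | (2R,3S)-5-(benzyloxy)-2-methyl-2-(prop-2-en-1-yl)pentane-1,3-diol | c1ccccc1COCC[C@H](O)[C@@](C)(CO)CC=C | intermediate
18 | (2R,3S)-5-(benzyloxy)-1,3-bis[(TBS)oxy]-2-methyl-2-(prop-2-en-1-yl)pentane | c1ccccc1COCC[C@H](O[Si](C)(C)C(C)(C)C)[C@@](C)(CO[Si](C)(C)C(C)(C)C)CC=C | intermediate
19 | 9-[(4R,5S)-7-(benzyloxy)-5-[(TBS)oxy]-4-{[(TBS)oxy]methyl}-4-methylheptyl]-9-borabicyclo[3.3.1]nonane | c1ccccc1COCC[C@H](O[Si](C)(C)C(C)(C)C)[C@@](C)(CO[Si](C)(C)C(C)(C)C)CCCB1C2CCCC1CCC2 | intermediate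
20 | (4R,5S)-7-(benzyloxy)-5-[(TBS)oxy]-4-{[(TBS)oxy]methyl}-4-methylheptan-1-ol | c1ccccc1COCC[C@H](O[Si](C)(C)C(C)(C)C)[C@@](C)(CO[Si](C)(C)C(C)(C)C)CCCO | intermediate
21 | (4R,5S)-7-(benzyloxy)-5-[(TBS)oxy]-4-{[(TBS)oxy]methyl}-4-methylheptanal | c1ccccc1COCC[C@H](O[Si](C)(C)C(C)(C)C)[C@@](C)(CO[Si](C)(C)C(C)(C)C)CCC=O | intermediate
22 | (3E,7R,8S)-10-(benzyloxy)-8-[(TBS)oxy]-7-{[(TBS)oxy]methyl}-7-methyldec-3-en-2-one | c1ccccc1COCC[C@H](O[Si](C)(C)C(C)(C)C)[C@@](C)(CO[Si](C)(C)C(C)(C)C)CC/C=C/C(C)=O | intermediate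
23 | (2R,3E,7R,8S)-10-(benzyloxy)-8-[(TBS)oxy]-7-{[(TBS)oxy]methyl}-7-methyldec-3-en-2-ol | c1ccccc1COCC[C@H](O[Si](C)(C)C(C)(C)C)[C@@](C)(CO[Si](C)(C)C(C)(C)C)CC/C=C/[C@@H](C)O | intermediate
24 | (2R,3E,7R,8S)-10-(benzyloxy)-8-[(TBS)oxy]-7-{[(TBS)oxy]methyl}-7-methyldec-3-en-2-yl pyridine-2-carboxylate | c1ccccc1COCC[C@H](O[Si](C)(C)C(C)(C)C)[C@@](C)(CO[Si](C)(C)C(C)(C)C)CC/C=C/[C@@H](C)OC(=O)c1ccccn1 | intermediate
25 | (2E,4S,7R,8S)-10-(benzyloxy)-8-[(TBS)oxy]-7-{[(TBS)oxy]methyl}-7-methyl-4-(propan-2-yl)dec-2-ene | c1ccccc1COCC[C@H](O[Si](C)(C)C(C)(C)C)[C@@](C)(CO[Si](C)(C)C(C)(C)C)CC[C@@H](C(C)C)/C=C/C | intermediate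
26 | (3S,4R,7S,8E)-3-[(TBS)oxy]-4-{[(TBS)oxy]methyl}-4-methyl-7-(propan-2-yl)dec-8-en-1-ol | OCC[C@H](O[Si](C)(C)C(C)(C)C)[C@@](C)(CO[Si](C)(C)C(C)(C)C)CC[C@@H](C(C)C)/C=C/C | intermediate
27 | (3S,4R,7S,8E)-3-[(TBS)oxy]-4-{[(TBS)oxy]methyl}-4-methyl-7-(propan-2-yl)dec-8-enal | O=CC[C@H](O[Si](C)(C)C(C)(C)C)[C@@](C)(CO[Si](C)(C)C(C)(C)C)CC[C@@H](C(C)C)/C=C/C | intermediate
28 | (4S,5R,8S,9E)-4-[(TBS)oxy]-5-{[(TBS)oxy]methyl}-5-methyl-8-(propan-2-yl)undec-9-en-1-yne | C#CC[C@H](O[Si](C)(C)C(C)(C)C)[C@@](C)(CO[Si](C)(C)C(C)(C)C)CC[C@@H](C(C)C)/C=C/C | intermediate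
29 | (2S,5R,6S)-6-[(TBS)oxy]-5-{[(TBS)oxy]methyl}-5-methyl-2-(propan-2-yl)non-8-ynal | C#CC[C@H](O[Si](C)(C)C(C)(C)C)[C@@](C)(CO[Si](C)(C)C(C)(C)C)CC[C@@H](C(C)C)C=O | intermediate
30 | (2S,5R,6S)-6-[(TBS)oxy]-5-{[(TBS)oxy]methyl}-5-methyl-2-(propan-2-yl)non-8-yn-1-ol | C#CC[C@H](O[Si](C)(C)C(C)(C)C)[C@@](C)(CO[Si](C)(C)C(C)(C)C)CC[C@@H](C(C)C)CO | intermediate
31 | (E)-alkenyl(dimethyl)alane from syn-methylalumination of 30, C1 oxygen as its dimethylaluminium alkoxide | C[Al](C)/C=C(\C)C[C@H](O[Si](C)(C)C(C)(C)C)[C@@](C)(CO[Si](C)(C)C(C)(C)C)CC[C@@H](C(C)C)CO[Al](C)C | intermediate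
32 | (2S,5R,6S,8E)-6-[(TBS)oxy]-5-{[(TBS)oxy]methyl}-9-iodo-5,8-dimethyl-2-(propan-2-yl)non-8-en-1-ol | I/C=C(\C)C[C@H](O[Si](C)(C)C(C)(C)C)[C@@](C)(CO[Si](C)(C)C(C)(C)C)CC[C@@H](C(C)C)CO | intermediate
33 | 5-{[(2S,5R,6S,8E)-6-[(TBS)oxy]-5-{[(TBS)oxy]methyl}-9-iodo-5,8-dimethyl-2-(propan-2-yl)non-8-en-1-yl]sulfanyl}-1-phenyl-1H-tetrazole | I/C=C(\C)C[C@H](O[Si](C)(C)C(C)(C)C)[C@@](C)(CO[Si](C)(C)C(C)(C)C)CC[C@@H](C(C)C)CSc1nnnn1-c1ccccc1 | intermediate
34 | 5-{[(2S,5R,6S,8E)-6-[(TBS)oxy]-5-{[(TBS)oxy]methyl}-9-iodo-5,8-dimethyl-2-(propan-2-yl)non-8-en-1-yl]sulfonyl}-1-phenyl-1H-tetrazole | I/C=C(\C)C[C@H](O[Si](C)(C)C(C)(C)C)[C@@](C)(CO[Si](C)(C)C(C)(C)C)CC[C@@H](C(C)C)CS(=O)(=O)c1nnnn1-c1ccccc1 | intermediate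
35 | potassium α-sulfonyl carbanion of 34 | [K+].I/C=C(\C)C[C@H](O[Si](C)(C)C(C)(C)C)[C@@](C)(CO[Si](C)(C)C(C)(C)C)CC[C@@H](C(C)C)[CH-]S(=O)(=O)c1nnnn1-c1ccccc1 | intermediate
36 | (3R,4E,6S,9R,10S,12E)-10-[(TBS)oxy]-9-{[(TBS)oxy]methyl}-13-iodo-3,9,12-trimethyl-6-(propan-2-yl)-3-[(TES)oxy]trideca-1,4,12-triene | I/C=C(\C)C[C@H](O[Si](C)(C)C(C)(C)C)[C@@](C)(CO[Si](C)(C)C(C)(C)C)CC[C@@H](C(C)C)/C=C/[C@](C)(O[Si](CC)(CC)CC)C=C | intermediate
37 | B-alkyl-9-BBN adduct of 36 (boron on the former terminal vinyl carbon, C5 of the ring) | I/C=C(\C)C[C@H](O[Si](C)(C)C(C)(C)C)[C@@](C)(CO[Si](C)(C)C(C)(C)C)CC[C@@H](C(C)C)/C=C/[C@](C)(O[Si](CC)(CC)CC)CCB1C2CCCC1CCC2 | intermediate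
38 | (1S,3E,7R,8E,10S,13R)-1-[(TBS)oxy]-13-{[(TBS)oxy]methyl}-3,7,13-trimethyl-10-(propan-2-yl)-7-[(TES)oxy]cyclotrideca-3,8-diene | CC(C)(C)[Si](C)(C)O[C@H]1C/C(C)=C/CC[C@@](C)(O[Si](CC)(CC)CC)/C=C/[C@H](C(C)C)CC[C@]1(C)CO[Si](C)(C)C(C)(C)C | intermediate
39 | (1S,3E,7R,8E,10S,13R)-13-(hydroxymethyl)-3,7,13-trimethyl-10-(propan-2-yl)cyclotrideca-3,8-diene-1,7-diol | O[C@H]1C/C(C)=C/CC[C@@](C)(O)/C=C/[C@H](C(C)C)CC[C@]1(C)CO | intermediate
40 | (1S,3E,7R,8E,10S,13S)-13-formyl-3,7,13-trimethyl-10-(propan-2-yl)cyclotrideca-3,8-diene-1,7-diol | O[C@H]1C/C(C)=C/CC[C@@](C)(O)/C=C/[C@H](C(C)C)CC[C@]1(C)C=O | intermediate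
41 | (1S,3E,7R,8E,10S,13S)-13-formyl-7-hydroxy-3,7,13-trimethyl-10-(propan-2-yl)cyclotrideca-3,8-dien-1-yl acetate | CC(=O)O[C@H]1C/C(C)=C/CC[C@@](C)(O)/C=C/[C@H](C(C)C)CC[C@]1(C)C=O | target

## Step count and risks

Total step count: 32 (steps 1–9 for aldehyde 10, steps 10–27 for sulfone 34, steps 28–32 for union, ring closure and endgame).
Longest linear sequence: 23 steps (11 → 41, steps 10–32).

Three steps most likely to fail:

1. Step 29 (macrocyclic B-alkyl Suzuki coupling). Oligomerisation, protodeboronation or strain in the 13-membered ring could defeat it. The fallback changes the ring-closing bond from C4–C5 to C8=C9; it sets out from 8 and 34 and comes back at 38. Pivalate 8 is hydroborated with 9-BBN to the alkylborane F1, which is coupled intermolecularly with vinyl iodide 34 (PdCl2(dppf), AsPh3, Cs2CO3, DMF/H2O) to give the seco-sulfone pivalate F2. Reduction with i-Bu2AlH gives the seco-sulfone alcohol F3 and Dess–Martin oxidation the seco-sulfone aldehyde F4. Slow addition of F4 to KN(SiMe3)2 in DME at high dilution then closes the ring by an intramolecular Julia–Kocienski olefination to 38.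

2. Step 20 (anti-SN2' substitution with isopropyl). α-Attack or reaction through the methyl-eclipsed conformer would erode regioselectivity and the configuration at C10. The fallback uses intramolecular syn delivery instead; it sets out from enone 22 and comes back at 25. Enone 22 is reduced with the (R)-configured CBS catalyst and catecholborane to the (2S)-allylic alcohol F5, which is converted with phenyl isocyanate into the N-phenylcarbamate F6. Deprotonation (MeLi), CuI and then i-PrLi (THF, −78 → 0 °C) give a carbamate-bound cuprate that transfers isopropyl syn to the leaving group; syn attack on the (2S) series gives the same (4S,E) product 25.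

3. Step 12 (quaternary centre by dianion allylation). O-alkylation, retro-aldol cleavage or a modest diastereomer ratio are possible. The fallback uses a cyclic acetal enolate; it sets out from 14 and comes back at 17. Ester 14 is saponified (LiOH, THF/H2O) to the hydroxy acid F7, which is condensed with pivalaldehyde (TsOH cat., CH2Cl2, MgSO4) to the cis-dioxanone F8. Its lithium enolate (LiN(iPr)2, THF, −78 °C) is allylated trans to the C6 side chain to give the allylated dioxanone F9, and LiAlH4 reduction opens F9 to diol 17.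

## Further compounds

F1 | step 29 | 9-{(3R)-4-[(2,2-dimethylpropanoyl)oxy]-3-methyl-3-[(triethylsilyl)oxy]butyl}-9-borabicyclo[3.3.1]nonane | CC(C)(C)C(=O)OC[C@](C)(O[Si](CC)(CC)CC)CCB1C2CCCC1CCC2
F2 | step 29 | (2R,5E,8S,9R,12S)-8-[(TBS)oxy]-9-{[(TBS)oxy]methyl}-2,6,9-trimethyl-13-(PT-sulfonyl)-12-(propan-2-yl)-2-[(TES)oxy]tridec-5-en-1-yl 2,2-dimethylpropanoate | CC(C)(C)C(=O)OC[C@](C)(O[Si](CC)(CC)CC)CC/C=C(\C)C[C@H](O[Si](C)(C)C(C)(C)C)[C@@](C)(CO[Si](C)(C)C(C)(C)C)CC[C@@H](C(C)C)CS(=O)(=O)c1nnnn1-c1ccccc1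
F3 | step 29 | (2R,5E,8S,9R,12S)-8-[(TBS)oxy]-9-{[(TBS)oxy]methyl}-2,6,9-trimethyl-13-(PT-sulfonyl)-12-(propan-2-yl)-2-[(TES)oxy]tridec-5-en-1-ol | OC[C@](C)(O[Si](CC)(CC)CC)CC/C=C(\C)C[C@H](O[Si](C)(C)C(C)(C)C)[C@@](C)(CO[Si](C)(C)C(C)(C)C)CC[C@@H](C(C)C)CS(=O)(=O)c1nnnn1-c1ccccc1
F4 | step 29 | (2R,5E,8S,9R,12S)-8-[(TBS)oxy]-9-{[(TBS)oxy]methyl}-2,6,9-trimethyl-13-(PT-sulfonyl)-12-(propan-2-yl)-2-[(TES)oxy]tridec-5-enal | O=C[C@](C)(O[Si](CC)(CC)CC)CC/C=C(\C)C[C@H](O[Si](C)(C)C(C)(C)C)[C@@](C)(CO[Si](C)(C)C(C)(C)C)CC[C@@H](C(C)C)CS(=O)(=O)c1nnnn1-c1ccccc1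
F5 | step 20 | (2S,3E,7R,8S)-10-(benzyloxy)-8-[(TBS)oxy]-7-{[(TBS)oxy]methyl}-7-methyldec-3-en-2-ol | c1ccccc1COCC[C@H](O[Si](C)(C)C(C)(C)C)[C@@](C)(CO[Si](C)(C)C(C)(C)C)CC/C=C/[C@H](C)O
F6 | step 20 | (2S,3E,7R,8S)-10-(benzyloxy)-8-[(TBS)oxy]-7-{[(TBS)oxy]methyl}-7-methyldec-3-en-2-yl N-phenylcarbamate | c1ccccc1COCC[C@H](O[Si](C)(C)C(C)(C)C)[C@@](C)(CO[Si](C)(C)C(C)(C)C)CC/C=C/[C@H](C)OC(=O)Nc1ccccc1
F7 | step 12 | (2S,3S)-5-(benzyloxy)-3-hydroxy-2-methylpentanoic acid | OC(=O)[C@@H](C)[C@@H](O)CCOCc1ccccc1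
F8 | step 12 | (2S,5S,6S)-6-[2-(benzyloxy)ethyl]-2-tert-butyl-5-methyl-1,3-dioxan-4-one | CC(C)(C)[C@@H]1OC(=O)[C@@H](C)[C@H](CCOCc2ccccc2)O1
F9 | step 12 | (2S,5S,6S)-6-[2-(benzyloxy)ethyl]-2-tert-butyl-5-methyl-5-(prop-2-en-1-yl)-1,3-dioxan-4-one | CC(C)(C)[C@@H]1OC(=O)[C@@](C)(CC=C)[C@H](CCOCc2ccccc2)O1
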